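**Assumption (remark on the chemistry):** boronic esters of the (R,R)-diol 2 are taken to give (αS)-α-chloro boronic esters with (dichloromethyl)lithium, and a Grignard reagent is taken to displace that chloride with inversion. On this basis the (R,R)-diol leads to 11 as drawn and the (S,S)-diol to the mirror-image series. Compounds 8 and 18 are taken as purchasable, 8 being used fresh.

## Structural features

Target 22 is a single γ-butyrolactone ring (O1, C2 carbonyl, C3, C4, C5) with a 3,4-dihydroxybenzyl arm on C3 and a 3,4-dimethoxybenzyl arm on C4. C3 and C4 are adjacent stereocentres, both R, with the two arms trans. C3 is α to the carbonyl, so it can be set by enolate chemistry and corrected by base, and the trans arrangement is also the thermodynamically preferred one. C4 is a CH bearing three carbon arms of similar size (C5, the dimethoxybenzyl CH2 and C3) with no activating group, so its configuration must be set absolutely and cannot be repaired later. The free catechol is the fragile group, being oxidised readily in base and air, and the dimethoxyphenyl ring is open to electrophilic halogenation. The two aryl rings differ only in O-substitution, so they are best kept on separate fragments. The key step treats C4 as a carbenoid carbon on boron: the C5–C4 and C4–CH2(aryl) bonds are made by two successive boron-to-carbon shifts, and boron stays on C4 as the handle for C3.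

## Logic of the disconnections

**22 ⇒ 21.** The two aryl O–CH2Ph bonds are cut. The catechol is carried as its dibenzyl ether so that it is released last, under neutral conditions. Every earlier intermediate is then a robust ether. The forward hydrogenolysis must leave the lactone and the benzylic C–C bonds alone, which is normal for this reaction.

**21 ⇒ 17 + 19.** The C3–CH2(aryl) bond is cut. C3 is the enolisable carbon, and the C4 substituent should send the incoming benzyl group to the opposite face, which is the trans (3R,4R) relation. This removes one stereocentre and one aryl ring, and the two rings never have to be told apart. The forward step must stop at mono-alkylation, and 19 has to be made fresh from 18.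

**17 ⇒ 15 (through 16).** The acyl–oxygen bond O1–C2 is cut and the C5 oxygen is covered as a benzyl ether. A γ-hydroxy acid closes to the lactone by itself, so the ring costs no separate step. The forward step is a hydrogenolysis of an alkyl benzyl ether that must spare the dimethoxyphenyl ring.

**15 ⇒ 12 (through 13 and 14).** The C2–C3 bond is cut. The carboxyl carbon is traced back to a one-carbon halocarbenoid inserted into a primary C–B bond, whose halogen-bearing carbon is then oxidised directly to the acid level. This saves the separate alcohol and aldehyde stages. The oxidant must not chlorinate the electron-rich ring.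

**12 ⇒ 11.** The C3–C4 bond is cut: C3 is a methylene inserted into the C4–B bond with retention at C4. A second halocarbenoid and benzyl-Grignard cycle on 11 could bring in C3 together with the catechol arm, but under the same director it would place C3 in the cis (3S) relation. That would require a late base equilibration and a second benzylic Grignard reagent. Carrying C3 as a plain CH2 and alkylating the lactone later avoids both.

**11 ⇒ 7 + 9 + a C1 carbenoid (key).** The C5–C4 and C4–CH2(aryl) bonds are cut at the same carbon. Three simple components result, and the only stereocentre that cannot be epimerised is set by the diol on boron. The forward step needs clean carbon migration in both shifts and a usable benzylic Grignard reagent.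

**7 ⇒ 4 + 5; 4 ⇒ 1 + 2; 9 ⇒ 8.** The C–O bond of the benzyloxymethyl group, the B–O bonds to the diol and the C–Mg bond are cut. These lead back to bulk chemicals and the recoverable diol. The forward steps are standard boron substitution, transesterification and magnesium insertion.

## Other disconnections considered

**Alternative 1:** The cut is the C4–C5 bond, together with the C3–H bond. C5 would come from a bromomethylsilyl group tethered to a benzylic carbinol that later becomes the CH2 of the dimethoxybenzyl arm.

- Forward step: silyl ether A2, with a tin hydride and a radical initiator, should give a silicon-bound CH2 radical that closes 5-exo onto the β-carbon of the enoate. Hydrogen transfer to the ester-stabilised radical would give oxasilolane A1, with the C4 substituent trans to the ring aryl group and C3 as a mixture.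
- In favour: the whole skeleton with both aryl arms is in place before the key step. C4 is set by 1,2-induction from an oxygenated centre that is readily made enantioselectively. The conditions tolerate acetals and esters and need no cryogenics.
- Against: the controlling carbinol is sacrificial and must be removed by benzylic deoxygenation after the C–Si bond is oxidised. After that oxidation two hydroxyls both sit γ to the ester, so lactonisation is regiochemically ambiguous. C3 needs a base equilibration, and tin is used stoichiometrically.
- Comparison: on structure the tether plan is the equal or the better, because it is convergent and brings both arms in early. On mechanism it relies on the diastereomer ratio of a kinetic radical cyclisation, whereas the chosen plan uses two stereospecific migrations under a director with no epimerisable intermediate. On step economy the oxidation, deoxygenation, equilibration and acetal removal after A1 should make it longer than the chosen plan.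

**Alternative 2:** The cut is the C3–C4 bond plus the O1–C5 bond, the lactone oxygen being inserted later into a temporary C2–C5 bond.

- Forward step: amide A5 would be activated with a sulfonic anhydride and a hindered pyridine base to a keteniminium salt. This should add across the terminal alkene of A4 and give cyclobutanone A3 after hydrolysis. Oxidative ring expansion and ester removal would follow.
- In favour: the C3–C4 bond and both stereocentres would form in one step with the preferred trans relation. A4 is an article of commerce and A5 is close to one. On step count this is clearly the better plan on paper.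
- Against: in a Baeyer–Villiger oxidation of A3 the more substituted α-carbon (C3) is the better migrating group. Oxygen would therefore be expected to enter the C2–C3 bond and not the C2–C5 bond, which gives the wrong lactone substitution pattern for 22. The absolute sense rests on the face selectivity of an amine auxiliary towards an unactivated alkene. The keteniminium ion may acylate the electron-rich ring of A4. The pivalates must come off a base-sensitive lactone and catechol.
- Comparison: on structure the alternative is more direct. On mechanism its regiochemistry of oxygen insertion and its facial selectivity are both open, while every bond in the chosen plan forms at a predetermined atom. On step economy it is better only if the ring expansion can be directed.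

**Alternative 3:** The cut is the O1–C2 bond of a precursor A7 whose C4 carries two hydroxymethyl groups, so that C4 becomes a stereocentre only on lactonisation.

- Forward step: reversible acid-catalysed lactonisation should give A6 with the free CH2OH trans to the C3 benzyl group. The CH2OH would then be activated and coupled with an aryl-metal to build the dimethoxybenzyl arm, followed by debenzylation.
- In favour: C4 needs no asymmetric reaction, being relayed from C3, which auxiliary alkylation sets reliably. The equilibrium is self-correcting. No carbenoid at −100 °C and no benzylic Grignard reagent is needed, a point on which it is the better plan. Late arylation also suits analogue work.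
- Against: the energy gap between the two lactonisation modes may be small for a CH2OH group. The controlling centre C3 is the epimerisable one, so inversion at C3 followed by re-lactonisation through the other arm would form the enantiomer. The coupling at a β-branched primary carbon next to a lactone needs basic organometallics.
- Comparison: on structure the order is reversed (C3 first, C4 by relay), whereas the chosen plan fixes the non-epimerisable centre first. On mechanism an equilibrium is set against stereospecific migrations. On step economy the two are about equal.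

Key step: step 4

## Route

**Step 1**
Reactants: 1 triisopropyl borate; 2 (1R,2R)-1,2-dicyclohexylethane-1,2-diol [(R,R)-DICHED]
Product: 4 (4R,5R)-2-(bromomethyl)-4,5-dicyclohexyl-1,3,2-dioxaborolane, via diisopropyl (bromomethyl)boronate 3 (not isolated)
Conditions: CH2Br2, n-BuLi, THF, −78 °C; MeSO3H, −78 °C → rt; then 2, rt
Reagents that add atoms: dibromomethane, BrCBr
Why: Bromine–lithium exchange gives (bromomethyl)lithium, which the borate traps at −78 °C as a stable tetracoordinate salt; acid releases 3 and transesterification with diol 2, driven by the stable five-membered dioxaborolane, gives 4 (standard preparation of halomethylboronic esters). No stereocentre is formed.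

**Step 2**
Reactants: 4 (4R,5R)-2-(bromomethyl)-4,5-dicyclohexyl-1,3,2-dioxaborolane; 5 benzyl alcohol
Product: 7 (4R,5R)-2-[(benzyloxy)methyl]-4,5-dicyclohexyl-1,3,2-dioxaborolane, via sodium benzyloxide 6 (not isolated)
Conditions: NaH, THF, 0 °C; then 4, DMSO, 0 °C → rt
Reagents that add atoms: none
Why: Benzyloxide adds to boron and the oxygen then shifts from boron to carbon with loss of bromide (1,2-metallate substitution of an α-halo boronic ester), which is far easier than direct SN2 at this carbon. The diol stereocentres are untouched.

**Step 3**
Reactants: 8 3,4-dimethoxybenzyl chloride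
Product: 9 (3,4-dimethoxybenzyl)magnesium chloride
Conditions: Mg turnings (excess), I2 (cat.), 2-MeTHF, 0 °C, slow addition
Reagents that add atoms: magnesium, [Mg]
Why: Insertion of magnesium into the benzylic C–Cl bond (Grignard formation); slow addition to excess metal in cold 2-MeTHF keeps the chloride concentration low and should limit Wurtz homocoupling.

**Step 4**
Reactants: 7 (4R,5R)-2-[(benzyloxy)methyl]-4,5-dicyclohexyl-1,3,2-dioxaborolane; 9 (3,4-dimethoxybenzyl)magnesium chloride
Product: 11 (4R,5R)-2-[(2S)-1-(benzyloxy)-3-(3,4-dimethoxyphenyl)propan-2-yl]-4,5-dicyclohexyl-1,3,2-dioxaborolane, via α-chloro boronate 10 (not isolated)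
Conditions: CH2Cl2, n-BuLi, THF, −100 °C; 7; ZnCl2 (2–3 equiv), −100 °C → rt; then crude 10, 9, THF, −78 °C → rt
Reagents that add atoms: dichloromethane, ClCCl (delivered as (dichloromethyl)lithium, [Li]C(Cl)Cl)
Why: Preformed (dichloromethyl)lithium adds to the trigonal boron of 7 to give a tetracoordinate ate complex; with ZnCl2 and warming the benzyloxymethyl group shifts from boron to the carbenoid carbon with loss of one chloride, which forms the C5–C4 bond and gives the (αS)-chloride 10. Grignard reagent 9 then adds to boron of 10 and its benzyl group migrates to the same carbon anti to the remaining chloride, with inversion, which forms the C4–CH2(aryl) bond and leaves boron on C4. The closest known reaction type is the Matteson homologation of a chiral diol boronic ester followed by Grignard displacement. No ring is closed. The single new stereocentre is controlled by the C2-symmetric (R,R)-diol: in the zinc-bridged transition state of the first shift the metal holds one ring oxygen and the departing chloride, so only one of the two diastereotopic chlorides can leave anti to the migrating carbon, and the stereospecific second shift turns the (αS)-chloride into the (S)-boronate. Neither 10 nor 11 has an acidic C–H at the new centre, and ZnCl2 binds the liberated chloride so that 10 is not inverted by chloride exchange. The step needs carbon and not ring oxygen to migrate and the β-benzyloxy group to stay in place; the first is secured by the poor migratory aptitude of the dioxaborolane oxygens, the second by the poor leaving-group ability of an alkoxide and by keeping both ate complexes cold until the shift sets in. Chloride 10 is carried forward crude after a quick pentane/aqueous NH4Cl wash to remove zinc salts, because chromatography would erode its configurational purity.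

**Step 5**
Reactants: 11 (4R,5R)-2-[(2S)-1-(benzyloxy)-3-(3,4-dimethoxyphenyl)propan-2-yl]-4,5-dicyclohexyl-1,3,2-dioxaborolane
Product: 12 (4R,5R)-2-[(2S)-3-(benzyloxy)-2-(3,4-dimethoxybenzyl)propyl]-4,5-dicyclohexyl-1,3,2-dioxaborolane
Conditions: BrCH2Cl, n-BuLi, THF, −78 °C → rt
Reagents that add atoms: bromochloromethane, ClCBr
Why: Matteson homologation with (chloromethyl)lithium generated in the presence of the boronic ester: the carbenoid adds to boron and the secondary alkyl group migrates to CH2 with loss of chloride and retention at C4, so the C3–C4 bond forms without touching the stereocentre.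

**Step 6**
Reactants: 12 (4R,5R)-2-[(2S)-3-(benzyloxy)-2-(3,4-dimethoxybenzyl)propyl]-4,5-dicyclohexyl-1,3,2-dioxaborolane
Product: 15 (3R)-4-(benzyloxy)-3-(3,4-dimethoxybenzyl)butanoic acid, via α-chloro boronate 13 (not isolated), via aldehyde 14 (not isolated)
Conditions: CH2Cl2, n-BuLi, THF, −100 °C; ZnCl2, −100 °C → rt; solvent exchange; then NaClO2, NaH2PO4, 2-methyl-2-butene, t-BuOH/H2O, rt
Reagents that add atoms: dichloromethane, ClCCl; sodium chlorite, [Na+].[O-]Cl=O
Why: A further Matteson homologation inserts the future carboxyl carbon C2 into the primary C–B bond; chlorite then attacks boron, the α-chloroalkyl group shifts to oxygen, the chloro-borate collapses to aldehyde 14 and this is oxidised on to the acid in the same flask (chlorite oxidation of an α-chloro boronic ester, then Pinnick oxidation). 2-Methyl-2-butene removes hypochlorite before it can chlorinate the dimethoxyphenyl ring, and the configuration of the CHCl carbon does not matter because that centre is destroyed.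

**Step 7**
Reactants: 15 (3R)-4-(benzyloxy)-3-(3,4-dimethoxybenzyl)butanoic acid
Product: 17 (4R)-4-(3,4-dimethoxybenzyl)oxolan-2-one, via hydroxy acid 16 (not isolated)
Conditions: H2 (1 atm), Pd/C, EtOAc, rt; then TsOH (cat.), CH2Cl2, rt
Reagents that add atoms: none
Why: Hydrogenolysis of the alkyl benzyl ether frees the C5 hydroxyl, and γ-hydroxy acid 16 closes to the five-membered lactone on trace acid (5-exo-trig acyl substitution). C4 takes no part and keeps its configuration.

**Step 8**
Reactants: 18 [3,4-bis(benzyloxy)phenyl]methanol
Product: 19 1,2-bis(benzyloxy)-4-(bromomethyl)benzene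
Conditions: PBr3, CH2Cl2, 0 °C
Reagents that add atoms: phosphorus tribromide, BrP(Br)Br
Why: Conversion of a benzylic alcohol into the bromide through its phosphite ester (SN2 by bromide); the aryl benzyl ethers should survive at 0 °C, and the bromide is used at once.

**Step 9**
Reactants: 17 (4R)-4-(3,4-dimethoxybenzyl)oxolan-2-one; 19 1,2-bis(benzyloxy)-4-(bromomethyl)benzene
Product: 21 (3R,4R)-3-[3,4-bis(benzyloxy)benzyl]-4-(3,4-dimethoxybenzyl)oxolan-2-one, via lithium enolate 20 (not isolated)
Conditions: LiN(SiMe3)2, THF, −78 °C; then 19, DMPU, −78 → −30 °C
Reagents that add atoms: none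
Why: Kinetic deprotonation gives enolate 20, which should be alkylated on the face opposite the C4 benzyl group (1,2-induction in a five-membered enolate, the established alkylation of β-benzyl-γ-butyrolactones), so C3 is set trans to C4, that is 3R. Trans is also the thermodynamically preferred arrangement, so any cis material can be corrected by base.

**Step 10**
Reactants: 21 (3R,4R)-3-[3,4-bis(benzyloxy)benzyl]-4-(3,4-dimethoxybenzyl)oxolan-2-one
Product: 22 (3R,4R)-3-(3,4-dihydroxybenzyl)-4-(3,4-dimethoxybenzyl)oxolan-2-one (3'-O-demethylarctigenin)
Conditions: H2 (1 atm), Pd/C, EtOAc/MeOH, rt; filtration under argon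
Reagents that add atoms: none
Why: Hydrogenolysis of the two aryl benzyl ethers is fast and neutral; it should leave the lactone, the methyl ethers and both stereocentres untouched and releases the air-sensitive catechol only at the end.

## Compound list

1 | triisopropyl borate | CC(C)OB(OC(C)C)OC(C)C | starting material
2 | (1R,2R)-1,2-dicyclohexylethane-1,2-diol [(R,R)-DICHED] | O[C@H](C1CCCCC1)[C@H](O)C1CCCCC1 | starting material
3 | diisopropyl (bromomethyl)boronate | CC(C)OB(CBr)OC(C)C | intermediate
4 | (4R,5R)-2-(bromomethyl)-4,5-dicyclohexyl-1,3,2-dioxaborolane | BrCB1O[C@H](C2CCCCC2)[C@@H](C2CCCCC2)O1 | intermediate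
5 | benzyl alcohol | OCc1ccccc1 | starting material
6 | sodium benzyloxide | [Na+].[O-]Cc1ccccc1 | intermediate
7 | (4R,5R)-2-[(benzyloxy)methyl]-4,5-dicyclohexyl-1,3,2-dioxaborolane | C(OCc1ccccc1)B1O[C@H](C2CCCCC2)[C@@H](C2CCCCC2)O1 | intermediate
8 | 3,4-dimethoxybenzyl chloride | COc1ccc(CCl)cc1OC | starting material
9 | (3,4-dimethoxybenzyl)magnesium chloride | COc1ccc(C[Mg]Cl)cc1OC | intermediate
10 | (4R,5R)-2-[(1S)-2-(benzyloxy)-1-chloroethyl]-4,5-dicyclohexyl-1,3,2-dioxaborolane | Cl[C@H](COCc1ccccc1)B1O[C@H](C2CCCCC2)[C@@H](C2CCCCC2)O1 | intermediate
11 | (4R,5R)-2-[(2S)-1-(benzyloxy)-3-(3,4-dimethoxyphenyl)propan-2-yl]-4,5-dicyclohexyl-1,3,2-dioxaborolane | COc1ccc(C[C@H](B2O[C@H](C3CCCCC3)[C@@H](C3CCCCC3)O2)COCc2ccccc2)cc1OC | intermediate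
12 | (4R,5R)-2-[(2S)-3-(benzyloxy)-2-(3,4-dimethoxybenzyl)propyl]-4,5-dicyclohexyl-1,3,2-dioxaborolane | COc1ccc(C[C@H](CB2O[C@H](C3CCCCC3)[C@@H](C3CCCCC3)O2)COCc2ccccc2)cc1OC | intermediate
13 | (4R,5R)-2-[(1S,3R)-4-(benzyloxy)-1-chloro-3-(3,4-dimethoxybenzyl)butyl]-4,5-dicyclohexyl-1,3,2-dioxaborolane | COc1ccc(C[C@H](C[C@@H](Cl)B2O[C@H](C3CCCCC3)[C@@H](C3CCCCC3)O2)COCc2ccccc2)cc1OC | intermediate
14 | (3R)-4-(benzyloxy)-3-(3,4-dimethoxybenzyl)butanal | COc1ccc(C[C@H](CC=O)COCc2ccccc2)cc1OC | intermediate
15 | (3R)-4-(benzyloxy)-3-(3,4-dimethoxybenzyl)butanoic acid | COc1ccc(C[C@H](CC(=O)O)COCc2ccccc2)cc1OC | intermediate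
16 | (3R)-3-(3,4-dimethoxybenzyl)-4-hydroxybutanoic acid | COc1ccc(C[C@H](CC(=O)O)CO)cc1OC | intermediate
17 | (4R)-4-(3,4-dimethoxybenzyl)oxolan-2-one | COc1ccc(C[C@H]2COC(=O)C2)cc1OC | intermediate
18 | [3,4-bis(benzyloxy)phenyl]methanol | OCc1ccc(OCc2ccccc2)c(OCc2ccccc2)c1 | starting material
19 | 1,2-bis(benzyloxy)-4-(bromomethyl)benzene | BrCc1ccc(OCc2ccccc2)c(OCc2ccccc2)c1 | intermediate
20 | lithium (4R)-4-(3,4-dimethoxybenzyl)-4,5-dihydrofuran-2-olate | COc1ccc(C[C@H]2COC(O[Li])=C2)cc1OC | intermediate
21 | (3R,4R)-3-[3,4-bis(benzyloxy)benzyl]-4-(3,4-dimethoxybenzyl)oxolan-2-one | COc1ccc(C[C@H]2COC(=O)[C@@H]2Cc2ccc(OCc3ccccc3)c(OCc3ccccc3)c2)cc1OC | intermediate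
22 | (3R,4R)-3-(3,4-dihydroxybenzyl)-4-(3,4-dimethoxybenzyl)oxolan-2-one (3'-O-demethylarctigenin) | COc1ccc(C[C@H]2COC(=O)[C@@H]2Cc2ccc(O)c(O)c2)cc1OC | target

## Step count and least certain steps

Total step count: 10. Longest linear sequence: 8 steps (steps 1, 2, 4, 5, 6, 7, 9, 10); steps 3 and 8 make the two side fragments.

**Step 4 (key step).** The most likely failure is a sluggish first shift, because the migrating carbon carries oxygen and is electron-poor. That would leave time for chloride exchange to erode the configuration of the α-chloride. A second risk is expulsion of the β-benzyloxy group from the ate complex during the Grignard stage.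
The fallback permutes the three components so that an ordinary benzyl group migrates and no β-oxygen is present. It sets out from 9 (with 1 and 2) and comes back at 17. Grignard reagent 9 is quenched with 1 and esterified with 2 to give (4R,5R)-4,5-dicyclohexyl-2-(3,4-dimethoxybenzyl)-1,3,2-dioxaborolane F1. (Dichloromethyl)lithium and ZnCl2 give the (1S)-chloride F2. tert-Butyl lithioacetate displaces the chloride with inversion to give the β-boryl ester F3. (Chloromethyl)lithium inserts CH2 to give F4, NaOH/H2O2 gives the hydroxy ester F5, and CF3CO2H closes it to 17. With the same (R,R)-diol the order "benzyl migrates, acetate arm enters, boron becomes C5" gives the same spatial arrangement at C4. This fallback bypasses steps 5 to 7.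

**Step 3.** Wurtz-type homocoupling, in which the Grignard reagent attacks unreacted electron-rich benzylic chloride, may consume much of the material. The fallback makes the benzylic carbanion with no carbon electrophile present. It sets out from 8 and comes back at 9. PhSNa converts 8 into 3,4-dimethoxybenzyl phenyl sulfide F6. Reductive cleavage with lithium 4,4'-di-tert-butylbiphenylide at −78 °C gives (3,4-dimethoxybenzyl)lithium F7, and MgCl2 converts this into 9.

**Step 6.** Attack of chlorite on the hindered boron may be slow, and hypochlorite may chlorinate the dimethoxyphenyl ring faster than the scavenger removes it. The fallback separates carbon insertion from oxidation. It sets out from 12 and comes back at 15. A second (chloromethyl)lithium insertion gives the homologous boronic ester F8. NaOH/H2O2 gives (3R)-4-(benzyloxy)-3-(3,4-dimethoxybenzyl)butan-1-ol F9, and TEMPO with PhI(OAc)2 in MeCN/H2O oxidises this to 15.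

**Step 9.** Proton transfer between product and enolate may lead to double alkylation and returned 17, made worse by decomposition of the labile bromide 19. The fallback replaces alkylation by an aldol condensation and reduction. It sets out from 17 (through enolate 20) and comes back at 21. Addition of 20 to 3,4-bis(benzyloxy)benzaldehyde F10 gives aldol adduct F11. TsOH in hot toluene dehydrates it to the (E)-benzylidene lactone F12. Conjugate reduction with NaBH4 and NiCl2·6H2O gives 21 together with its C3 epimer F13, and DBU in toluene equilibrates the mixture towards the trans isomer 21.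

## Further compounds

F1 | step 4 | (4R,5R)-4,5-dicyclohexyl-2-(3,4-dimethoxybenzyl)-1,3,2-dioxaborolane | COc1ccc(CB2O[C@H](C3CCCCC3)[C@@H](C3CCCCC3)O2)cc1OC
F2 | step 4 | (4R,5R)-2-[(1S)-1-chloro-2-(3,4-dimethoxyphenyl)ethyl]-4,5-dicyclohexyl-1,3,2-dioxaborolane | COc1ccc(C[C@@H](Cl)B2O[C@H](C3CCCCC3)[C@@H](C3CCCCC3)O2)cc1OC
F3 | step 4 | tert-butyl (3R)-3-[(4R,5R)-4,5-dicyclohexyl-1,3,2-dioxaborolan-2-yl]-4-(3,4-dimethoxyphenyl)butanoate | COc1ccc(C[C@H](CC(=O)OC(C)(C)C)B2O[C@H](C3CCCCC3)[C@@H](C3CCCCC3)O2)cc1OC
F4 | step 4 | tert-butyl (3R)-3-{[(4R,5R)-4,5-dicyclohexyl-1,3,2-dioxaborolan-2-yl]methyl}-4-(3,4-dimethoxyphenyl)butanoate | COc1ccc(C[C@H](CC(=O)OC(C)(C)C)CB2O[C@H](C3CCCCC3)[C@@H](C3CCCCC3)O2)cc1OC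
F5 | step 4 | tert-butyl (3R)-4-(3,4-dimethoxyphenyl)-3-(hydroxymethyl)butanoate | COc1ccc(C[C@H](CC(=O)OC(C)(C)C)CO)cc1OC
F6 | step 3 | 3,4-dimethoxybenzyl phenyl sulfide | COc1ccc(CSc2ccccc2)cc1OC
F7 | step 3 | (3,4-dimethoxybenzyl)lithium | COc1ccc(C[Li])cc1OC
F8 | step 6 | (4R,5R)-2-[(3S)-4-(benzyloxy)-3-(3,4-dimethoxybenzyl)butyl]-4,5-dicyclohexyl-1,3,2-dioxaborolane | COc1ccc(C[C@H](CCB2O[C@H](C3CCCCC3)[C@@H](C3CCCCC3)O2)COCc2ccccc2)cc1OC
F9 | step 6 | (3R)-4-(benzyloxy)-3-(3,4-dimethoxybenzyl)butan-1-ol | COc1ccc(C[C@H](CCO)COCc2ccccc2)cc1OC
F10 | step 9 | 3,4-bis(benzyloxy)benzaldehyde | O=Cc1ccc(OCc2ccccc2)c(OCc2ccccc2)c1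
F11 | step 9 | (4R)-3-{[3,4-bis(benzyloxy)phenyl](hydroxy)methyl}-4-(3,4-dimethoxybenzyl)oxolan-2-one (mixture at the two new centres) | COc1ccc(C[C@H]2COC(=O)C2C(O)c2ccc(OCc3ccccc3)c(OCc3ccccc3)c2)cc1OC
F12 | step 9 | (3E,4R)-3-[3,4-bis(benzyloxy)benzylidene]-4-(3,4-dimethoxybenzyl)oxolan-2-one | COc1ccc(C[C@H]2COC(=O)/C2=C/c2ccc(OCc3ccccc3)c(OCc3ccccc3)c2)cc1OC
F13 | step 9 | (3S,4R)-3-[3,4-bis(benzyloxy)benzyl]-4-(3,4-dimethoxybenzyl)oxolan-2-one | COc1ccc(C[C@H]2COC(=O)[C@H]2Cc2ccc(OCc3ccccc3)c(OCc3ccccc3)c2)cc1OC
A1 | alternative 1 | ethyl 3-[3,4-bis(methoxymethoxy)phenyl]-2-[(4S,5R)-5-(3,4-dimethoxyphenyl)-2,2-dimethyl-1,2-oxasilolan-4-yl]propanoate (both epimers at the ester-bearing carbon) | C[Si]1(C)C[C@@H](C(Cc2ccc(OCOC)c(OCOC)c2)C(=O)OCC)[C@H](c2ccc(OC)c(OC)c2)O1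
A2 | alternative 1 | ethyl (4R)-2-[3,4-bis(methoxymethoxy)benzyl]-4-{[(bromomethyl)dimethylsilyl]oxy}-4-(3,4-dimethoxyphenyl)but-2-enoate | CCOC(=O)C(Cc1ccc(OCOC)c(OCOC)c1)=C[C@@H](O[Si](C)(C)CBr)c1ccc(OC)c(OC)c1
A3 | alternative 2 | (2R,3S)-2-[3,4-bis(pivaloyloxy)benzyl]-3-(3,4-dimethoxybenzyl)cyclobutan-1-one (trans) | COc1ccc(C[C@H]2CC(=O)[C@@H]2Cc2ccc(OC(=O)C(C)(C)C)c(OC(=O)C(C)(C)C)c2)cc1OC
A4 | alternative 2 | methyl eugenol (4-allyl-1,2-dimethoxybenzene) | COc1ccc(CC=C)cc1OC
A5 | alternative 2 | 4-{3-[(2S,5S)-2,5-dimethylpyrrolidin-1-yl]-3-oxopropyl}-1,2-phenylene bis(2,2-dimethylpropanoate) (one enantiomer drawn; the sense of induction would decide which is needed) | C[C@H]1CC[C@H](C)N1C(=O)CCc1ccc(OC(=O)C(C)(C)C)c(OC(=O)C(C)(C)C)c1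
A6 | alternative 3 | (3R,4S)-3-[3,4-bis(benzyloxy)benzyl]-4-(hydroxymethyl)oxolan-2-one (trans) | OC[C@H]1COC(=O)[C@@H]1Cc1ccc(OCc2ccccc2)c(OCc2ccccc2)c1
A7 | alternative 3 | (2R)-2-[3,4-bis(benzyloxy)benzyl]-4-hydroxy-3-(hydroxymethyl)butanoic acid | OCC(CO)[C@@H](Cc1ccc(OCc2ccccc2)c(OCc2ccccc2)c1)C(=O)O
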